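**Retrosynthetic overview**

- Numbering: C1 is the ring C=O, C2 carries one prenyl, C3 and C5 carry the enol oxygens, C4 carries the acyl group, C6 carries two prenyls, and C7 is the side-chain carbonyl carbon.
- Feature: the four contiguous sp2 ring carbons C2–C5 carry C, O, C, O in turn, the imprint of two ynol-type alkynes (C2≡C3–O and C4≡C5–O) joined at C3–C4; C1=O with the quaternary gem-diprenyl C6 is the C=C=O of diprenylketene.
- Disconnections: 21 ⇐ hydrolysis of the C5 ethyl enol ether, oxidation of the C7 carbinol and removal of an O3–Si–O–C7 diisopropylsilylene from bicycle 18. 18 ⇐ [2+2+2] cycloaddition of silylene-tethered diyne 9 with ketene 17 on zerovalent nickel (bonds C3–C4, C1–C2, C5–C6).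
- Fragments: 9 comes from a Kowalski ynolate trapped in the same flask by chlorosilane 5 (ethoxyacetylene, 3-methylbutanal, iPr2SiCl2). 17 comes from diethyl malonate and prenyl bromide.
- Ring order: the temporary six-membered dioxasiline ring and the six-membered carbocycle form together in step 9; the dioxasiline is opened again in step 10.

Key step: step 9

Remark: lupulone has no stereocentre. The only stereocentre on the route, the C7 carbinol carbon made in step 1, is carried as a racemate and erased in step 11.

**Route**

Step 1
Reactants: 1 ethoxyacetylene; 2 3-methylbutanal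
Product: 4 rac-1-ethoxy-5-methylhex-1-yn-3-ol, via lithium ethoxyacetylide 3 (not isolated)
Conditions: n-BuLi (1.05 equiv), THF, −78 °C; then 2, −78 → −20 °C; H2O quench
Reagents that add atoms: none
Why: 1,2-addition of a lithium alkynylide to an aldehyde gives the carbinol (future C7) as a racemate, which is immaterial because this carbon becomes a carbonyl in step 11, and the non-acidic quench avoids Meyer–Schuster rearrangement of the ethoxyethynyl carbinol.

Step 2
Reactants: 4 rac-1-ethoxy-5-methylhex-1-yn-3-ol
Product: 5 rac-chloro[(1-ethoxy-5-methylhex-1-yn-3-yl)oxy]di(propan-2-yl)silane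
Conditions: iPr2SiCl2 (3 equiv), Et3N (1.5 equiv), CH2Cl2, 0 °C, slow addition of 4; pentane, filtration; excess iPr2SiCl2 removed at 0.1 mbar; used crude
Reagents that add atoms: dichlorodi(propan-2-yl)silane, CC(C)[Si](Cl)(Cl)C(C)C
Why: monosilylation of a secondary alcohol by an excess of a hindered dialkyldichlorosilane is the standard first half of an unsymmetrical silaketal synthesis, and the remaining Si–Cl bond survives until a stronger nucleophile is offered.

Step 3
Reactants: 6 ethyl 4-methylpent-3-enoate; 5 rac-chloro[(1-ethoxy-5-methylhex-1-yn-3-yl)oxy]di(propan-2-yl)silane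
Product: 9 rac-[(1-ethoxy-5-methylhex-1-yn-3-yl)oxy][(5-methylhex-4-en-1-yn-1-yl)oxy]di(propan-2-yl)silane, via lithium dibromoenolate 7 (not isolated), via lithium ynolate 8 (not isolated)
Conditions: CH2Br2, lithium 2,2,6,6-tetramethylpiperidide, THF, −78 °C; 6; LiN(SiMe3)2, −78 → −20 °C; n-BuLi, −78 °C → rt; then 5 (2.3 equiv), −78 → 0 °C; pentane, filtration through basic Al2O3; chromatography on Et3N-deactivated silica gel
Reagents that add atoms: dibromomethane, BrCBr
Why: Kowalski ynolate formation (LiCHBr2 adds to the ester, dibromo enolate 7 undergoes Br/Li exchange and carbenoid 1,2-shift of the CH2CH=CMe2 group to ynolate 8) followed by O-silylation of the ambident ynolate, which a hindered dialkyl(alkoxy)chlorosilane should give just as bulky trialkylchlorosilanes do in siloxyalkyne syntheses; the second equivalent of 5 takes up the lithium ethoxide released from 6, so that the ynolate is not left short of electrophile.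

Step 4
Reactants: 10 diethyl malonate; 11 prenyl bromide (1-bromo-3-methylbut-2-ene)
Product: 13 diethyl 2,2-bis(3-methylbut-2-en-1-yl)malonate, via diethyl monoprenylmalonate 12 (not isolated)
Conditions: NaH (2.4 equiv), 11 (2.3 equiv), THF–DMF, 0 → 50 °C
Reagents that add atoms: none
Why: double malonic ester alkylation by SN2 displacement at a reactive primary allylic bromide should run to the dialkylated ester in one pot.

Step 5
Reactants: 13 diethyl 2,2-bis(3-methylbut-2-en-1-yl)malonate
Product: 14 ethyl 5-methyl-2-(3-methylbut-2-en-1-yl)hex-4-enoate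
Conditions: LiCl (2 equiv), H2O (2 equiv), DMSO, 160 °C
Reagents that add atoms: none
Why: Krapcho dealkoxycarbonylation (chloride attack on the ethyl group, decarboxylation, protonation by water) removes one ester under neutral conditions that leave the acid-sensitive trisubstituted alkenes untouched.

Step 6
Reactants: 14 ethyl 5-methyl-2-(3-methylbut-2-en-1-yl)hex-4-enoate
Product: 15 5-methyl-2-(3-methylbut-2-en-1-yl)hex-4-enoic acid
Conditions: KOH, EtOH–H2O, reflux; then 1 M HCl to pH 3, 0 °C
Reagents that add atoms: potassium hydroxide, [K+].[OH-]
Why: saponification of an α,α-dialkyl ester, with cold and brief acidification so that acid-catalysed lactonisation onto a prenyl alkene does not set in.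

Step 7
Reactants: 15 5-methyl-2-(3-methylbut-2-en-1-yl)hex-4-enoic acid
Product: 16 5-methyl-2-(3-methylbut-2-en-1-yl)hex-4-enoyl chloride
Conditions: (COCl)2 (1.3 equiv), DMF (cat.), CH2Cl2, 0 °C → rt, argon sweep; short-path distillation
Reagents that add atoms: oxalyl chloride, O=C(Cl)C(=O)Cl
Why: Vilsmeier-catalysed conversion of an acid to its chloride, in which only gases are formed and HCl is swept out before it can add to the prenyl alkenes.

Step 8
Reactants: 16 5-methyl-2-(3-methylbut-2-en-1-yl)hex-4-enoyl chloride
Product: 17 diprenylketene (5-methyl-2-(3-methylbut-2-en-1-yl)hexa-1,4-dien-1-one)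
Conditions: Et3N (1.3 equiv), Et2O, rt → reflux; filtration under argon; bulb-to-bulb distillation; kept as a toluene solution at −20 °C
Reagents that add atoms: none
Why: dehydrochlorination of an α,α-dialkylacetyl chloride by a tertiary amine gives the ketoketene, and two primary-alkyl branches should make it slow enough to dimerise that it can be freed from the ammonium salt and distilled.

Step 9
Reactants: 9 rac-[(1-ethoxy-5-methylhex-1-yn-3-yl)oxy][(5-methylhex-4-en-1-yn-1-yl)oxy]di(propan-2-yl)silane; 17 diprenylketene
Product: 18 rac-5-ethoxy-4-(2-methylpropyl)-6,6,8-tris(3-methylbut-2-en-1-yl)-2,2-di(propan-2-yl)-4H-benzo[d][1,3,2]dioxasilin-7(6H)-one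
Conditions: Ni(cod)2 (10 mol%), 1,4-bis(diphenylphosphino)butane (10 mol%), toluene, 25 → 45 °C; 17 (1.5 equiv) added by syringe pump over 6 h, starting directly after the catalyst is added to 9; filtration through Et3N-deactivated silica gel
Reagents that add atoms: none
Why: Proposed new method: zerovalent nickel should couple the two tethered ynol-type alkynes oxidatively to a nickelacyclopentadiene (bond C3–C4), the electron-rich Ni–C2 alkenyl should then migrate to the electrophilic carbonyl carbon of η2-bound ketene 17 (bond C1–C2), and C–C reductive elimination from the seven-membered nickelacycle should form C5–C6; the closest known reaction type is the Ni(cod)2/bisphosphine-catalysed [2+2+2] cycloaddition of carbon-tethered diynes with disubstituted ketenes to 6,6-disubstituted cyclohexa-2,4-dienones, extended here to a silylene-tethered siloxyalkyne/alkoxyalkyne pair and a dialkylketene. The dioxasiline ring closes by intramolecular oxidative cyclisation across the four-atom O–Si–O–C7 tether, and the carbocycle closes by ketene C=C insertion followed by C(sp2)–C(sp3) reductive elimination. No stereocentre is created, since C6 carries two identical prenyl groups, and the racemic C7 centre is only carried through. The step needs head-to-tail union of the alkynes, which the tether enforces and polarity supports (C3 is the electrophilic α-carbon of the siloxyalkyne, C4 the nucleophilic β-carbon of the ethoxyalkyne). It also needs the ketene oriented with its carbonyl carbon on C2, which is expected because C2 is the nucleophilic β-carbon of the silyl enol ether whereas C5 is an α-alkoxyalkenyl carbon, and because the bulky diprenyl carbon then bonds to the smaller oxygen-substituted C5. Reaction at the ketene C=C in preference to its C=O follows the bisphosphine precedent, and slow addition of 17 keeps its concentration low so that the uncatalysed [2+2] cycloaddition with either ynol ether cannot compete.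

Step 10
Reactants: 18 rac-5-ethoxy-4-(2-methylpropyl)-6,6,8-tris(3-methylbut-2-en-1-yl)-2,2-di(propan-2-yl)-4H-benzo[d][1,3,2]dioxasilin-7(6H)-one
Product: 19 rac-5-ethoxy-3-hydroxy-4-(1-hydroxy-3-methylbutyl)-2,6,6-tris(3-methylbut-2-en-1-yl)cyclohexa-2,4-dien-1-one
Conditions: Bu4NF (2.5 equiv), AcOH (2.5 equiv), THF, 0 °C
Reagents that add atoms: none
Why: fluoride cleaves both Si–O bonds of the silylene (the enol silyl ether first), acetic acid buffering keeps the freed vinylogous acid and allylic carbinol away from strong base, and the C5 ethyl enol ether is inert to fluoride and blocks loss of water from C7.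

Step 11
Reactants: 19 rac-5-ethoxy-3-hydroxy-4-(1-hydroxy-3-methylbutyl)-2,6,6-tris(3-methylbut-2-en-1-yl)cyclohexa-2,4-dien-1-one
Product: 20 5-ethoxy-3-hydroxy-4-(3-methylbutanoyl)-2,6,6-tris(3-methylbut-2-en-1-yl)cyclohexa-2,4-dien-1-one
Conditions: Dess–Martin periodinane (1.3 equiv), pyridine (3 equiv), CH2Cl2, 0 °C
Reagents that add atoms: none
Why: Dess–Martin oxidation of the secondary allylic carbinol to the C7 ketone should be fast at 0 °C under pyridine buffering, C2 of the free enol is fully substituted so that no tricarbonyl can form, and the only stereocentre of the route disappears here.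

Step 12
Reactants: 20 5-ethoxy-3-hydroxy-4-(3-methylbutanoyl)-2,6,6-tris(3-methylbut-2-en-1-yl)cyclohexa-2,4-dien-1-one
Product: 21 lupulone
Conditions: LiOH (5 equiv), 1,4-dioxane–H2O (degassed), 70 °C, argon; then 1 M HCl to pH 3, 0 °C
Reagents that add atoms: lithium hydroxide, [Li+].[OH-]
Why: hydroxide adds to C5, the β-carbon of the C4=C5–C7=O vinylogous ester, and ethoxide is expelled (addition–elimination), while exclusion of air protects the oxidation-prone β-acid and cold acidification releases lupulone.

**Compound list**

1 | ethoxyacetylene | CCOC#C | starting material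
2 | 3-methylbutanal | CC(C)CC=O | starting material
3 | lithium ethoxyacetylide | [Li+].[C-]#COCC | intermediate (not isolated)
4 | rac-1-ethoxy-5-methylhex-1-yn-3-ol | CCOC#CC(O)CC(C)C | intermediate
5 | rac-chloro[(1-ethoxy-5-methylhex-1-yn-3-yl)oxy]di(propan-2-yl)silane | CCOC#CC(CC(C)C)O[Si](Cl)(C(C)C)C(C)C | intermediate
6 | ethyl 4-methylpent-3-enoate | CCOC(=O)CC=C(C)C | starting material
7 | lithium 1,1-dibromo-5-methylhexa-1,4-dien-2-olate | [Li+].[O-]C(CC=C(C)C)=C(Br)Br | intermediate (not isolated)
8 | lithium 5-methylhex-4-en-1-yn-1-olate | [Li+].[O-]C#CCC=C(C)C | intermediate (not isolated)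
9 | rac-[(1-ethoxy-5-methylhex-1-yn-3-yl)oxy][(5-methylhex-4-en-1-yn-1-yl)oxy]di(propan-2-yl)silane | CC(C)=CCC#CO[Si](C(C)C)(C(C)C)OC(CC(C)C)C#COCC | intermediate
10 | diethyl malonate | CCOC(=O)CC(=O)OCC | starting material
11 | prenyl bromide (1-bromo-3-methylbut-2-ene) | CC(C)=CCBr | starting material
12 | diethyl 2-(3-methylbut-2-en-1-yl)malonate | CCOC(=O)C(CC=C(C)C)C(=O)OCC | intermediate (not isolated)
13 | diethyl 2,2-bis(3-methylbut-2-en-1-yl)malonate | CCOC(=O)C(CC=C(C)C)(CC=C(C)C)C(=O)OCC | intermediate
14 | ethyl 5-methyl-2-(3-methylbut-2-en-1-yl)hex-4-enoate | CCOC(=O)C(CC=C(C)C)CC=C(C)C | intermediate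
15 | 5-methyl-2-(3-methylbut-2-en-1-yl)hex-4-enoic acid | OC(=O)C(CC=C(C)C)CC=C(C)C | intermediate
16 | 5-methyl-2-(3-methylbut-2-en-1-yl)hex-4-enoyl chloride | ClC(=O)C(CC=C(C)C)CC=C(C)C | intermediate
17 | diprenylketene (5-methyl-2-(3-methylbut-2-en-1-yl)hexa-1,4-dien-1-one) | O=C=C(CC=C(C)C)CC=C(C)C | intermediate
18 | rac-5-ethoxy-4-(2-methylpropyl)-6,6,8-tris(3-methylbut-2-en-1-yl)-2,2-di(propan-2-yl)-4H-benzo[d][1,3,2]dioxasilin-7(6H)-one | O=C1C(CC=C(C)C)=C2O[Si](C(C)C)(C(C)C)OC(CC(C)C)C2=C(OCC)C1(CC=C(C)C)CC=C(C)C | intermediate
19 | rac-5-ethoxy-3-hydroxy-4-(1-hydroxy-3-methylbutyl)-2,6,6-tris(3-methylbut-2-en-1-yl)cyclohexa-2,4-dien-1-one | O=C1C(CC=C(C)C)=C(O)C(C(O)CC(C)C)=C(OCC)C1(CC=C(C)C)CC=C(C)C | intermediate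
20 | 5-ethoxy-3-hydroxy-4-(3-methylbutanoyl)-2,6,6-tris(3-methylbut-2-en-1-yl)cyclohexa-2,4-dien-1-one | O=C1C(CC=C(C)C)=C(O)C(C(=O)CC(C)C)=C(OCC)C1(CC=C(C)C)CC=C(C)C | intermediate
21 | lupulone | CC(C)=CCC1=C(O)C(C(=O)CC(C)C)=C(O)C(CC=C(C)C)(CC=C(C)C)C1=O | target

**Step count**

Total step count: 12. Longest linear sequence: 9 steps (steps 4 to 12, from diethyl malonate).

**Steps most likely to fail**

1. Step 9. The uncatalysed [2+2] cycloaddition of the ketene onto either ynol ether may outrun nickel catalysis, the ketene may insert in the reverse orientation, or the diyne may oligomerise on nickel before the ketene arrives. Fallback by known chemistry, setting out from prenyl bromide 11 and coming back at lupulone 21: purchased phloroglucinol is acylated with 3-methylbutanoyl chloride (AlCl3, nitrobenzene–CH2Cl2, Friedel–Crafts) to phlorisovalerophenone F1. F1 is then C-prenylated three times with 11 in cold aqueous KOH; the third prenylation dearomatises the ring at the carbon that takes two prenyls and gives 21 directly, and under-prenylated by-products are removed by crystallisation.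

2. Step 3. LiCHBr2 may enolise the readily deprotonated β,γ-unsaturated ester instead of adding to its carbonyl group, the double bond may move into conjugation, and the lithium ethoxide set free from the ester may consume the chlorosilane faster than the ynolate does. Fallback, setting out from prenyl bromide 11 and coming back at diyne 9: 11 is coupled with ethynylmagnesium bromide under CuCl catalysis (THF) to 5-methylhex-4-en-1-yne F2. The lithium acetylide of F2 (n-BuLi, THF, −78 °C) is oxidised with lithium tert-butyl peroxide (from tert-butyl hydroperoxide and LiN(SiMe3)2) to ynolate 8, and 5 (1.2 equiv) is added to the same flask to give 9. No ester is involved, and the only alkoxide present is lithium tert-butoxide, which is too hindered to compete for 5 at low temperature.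

3. Step 8. Dehydrochlorination of the hindered α,α-dialkylacetyl chloride by Et3N may be slow, and the ammonium chloride that builds up may promote dimerisation of the ketene or its acylation by unreacted acid chloride. Fallback, setting out from acid 15 and coming back at ketene 17: 15 is converted into its dianion (LiN(iPr)2, 2.2 equiv, THF, −78 → 0 °C) and brominated with CBr4 at −78 °C to give 2-bromo-5-methyl-2-(3-methylbut-2-en-1-yl)hex-4-enoic acid F3. (COCl)2 with catalytic DMF converts F3 into 2-bromo-5-methyl-2-(3-methylbut-2-en-1-yl)hex-4-enoyl chloride F4. Activated Zn dust (THF, 0 °C → rt) then removes bromine and chlorine by reductive 1,2-elimination, with no amine or ammonium salt present, and 17 is taken up in pentane, filtered from the zinc salt and distilled.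

**Further compounds**

F1 | step 9 | phlorisovalerophenone (3-methyl-1-(2,4,6-trihydroxyphenyl)butan-1-one) | CC(C)CC(=O)c1c(O)cc(O)cc1O
F2 | step 3 | 5-methylhex-4-en-1-yne | CC(C)=CCC#C
F3 | step 8 | 2-bromo-5-methyl-2-(3-methylbut-2-en-1-yl)hex-4-enoic acid | OC(=O)C(Br)(CC=C(C)C)CC=C(C)C
F4 | step 8 | 2-bromo-5-methyl-2-(3-methylbut-2-en-1-yl)hex-4-enoyl chloride | ClC(=O)C(Br)(CC=C(C)C)CC=C(C)C
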